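**Plan**

- Ring numbering of the target: C1 and C4 carbonyls, C2 OH, C3 side chain, C5 OMe, C6 H; side chain C1'–C15' with the acetate on C2'.
- Retrosynthesis first removes the acetyl group and the C1 oxygen (para-oxidation of a C4 phenol). The benzene ring is then cut at C1–C2, C3–C4, C4–C5 and C1–C6.
- The enabling feature: C2 (oxygen) and C3 (chain) are adjacent and map onto a siloxyalkyne, while C4–C5–C6–C1, with oxygen on C4 and methoxy on C5, maps onto a (2-methoxyvinyl)ketene.
- Forward: tetradecanoyl chloride gives a β-keto ester, then the β-silyloxy ester, which is homologated by one carbon to the siloxyalkyne. The diazoketone comes from (E)-4-methoxybut-3-en-2-one. The only ring is closed in the benzannulation, followed by oxidation at C1, desilylation and acetylation.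
- The single stereocentre (C2', R) is set by RuCl2[(R)-BINAP] hydrogenation of the β-keto ester and is not touched afterwards.

Key step: step 6

Assumption: the target is handled as the 2-hydroxy-1,4-benzoquinone tautomer drawn in its SMILES; the crude acyl Meldrum's acid (step 1) and the crude trifluoroacetyl diketone (step 5) are carried on without purification.

**Step 1**
Reactants: 1 tetradecanoyl chloride; 2 Meldrum's acid
Product: 4 methyl 3-oxohexadecanoate, via acyl Meldrum's acid 3 (not isolated)
Conditions: pyridine, CH2Cl2, 0 °C → rt; dilute HCl wash, concentrate; then MeOH, reflux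
Reagents that add atoms: methanol, CO
Why: C-acylation of Meldrum's acid followed by thermal loss of acetone and CO2 to an acylketene that methanol traps is the standard Meldrum's acid route to β-keto esters and should give the C16 keto ester cleanly.

**Step 2**
Reactants: 4 methyl 3-oxohexadecanoate
Product: 5 methyl (3R)-3-hydroxyhexadecanoate
Conditions: H2 (50 atm), RuCl2[(R)-BINAP] (cat.), MeOH, 50 °C
Reagents that add atoms: none
Why: Noyori asymmetric hydrogenation of a β-keto ester, in which the ester-chelated ketone is reduced on the face dictated by (R)-BINAP on divalent ruthenium, should give the (R)-β-hydroxy ester and so set the only stereocentre of the target.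

**Step 3**
Reactants: 5 methyl (3R)-3-hydroxyhexadecanoate
Product: 6 methyl (3R)-3-(tert-butyldimethylsilyloxy)hexadecanoate
Conditions: TBSCl, imidazole, DMF, rt
Reagents that add atoms: tert-butyldimethylsilyl chloride, CC(C)(C)[Si](C)(C)Cl
Why: Imidazole-mediated silylation of a secondary alcohol is routine and gives an ether that should survive the organolithium, photochemical and thermal steps ahead without touching the stereocentre.

**Step 4**
Reactants: 6 methyl (3R)-3-(tert-butyldimethylsilyloxy)hexadecanoate
Product: 9 (R)-4-(tert-butyldimethylsilyloxy)-1-(triisopropylsilyloxy)heptadec-1-yne, via lithium dibromoenolate 7 (not isolated), via lithium ynolate 8 (not isolated)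
Conditions: CH2Br2, lithium 2,2,6,6-tetramethylpiperidide, THF, −78 °C; then 6; LiN(SiMe3)2, −78 → −20 °C; n-BuLi, −78 °C → rt; i-Pr3SiOTf, −78 → 0 °C
Reagents that add atoms: dibromomethane, BrCBr; triisopropylsilyl trifluoromethanesulfonate, CC(C)[Si](OS(=O)(=O)C(F)(F)F)(C(C)C)C(C)C
Why: Kowalski ester homologation, in which LiCHBr2 adds to the ester, the dibromo enolate 7 undergoes Br–Li exchange and the carbenoid rearranges by 1,2-alkyl shift to ynolate 8, should give the one-carbon-longer siloxyalkyne once the bulky silyl triflate captures the oxygen, the stereocentre never being deprotonated.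

**Step 5**
Reactants: 10 (E)-4-methoxybut-3-en-2-one
Product: 13 (E)-1-diazo-4-methoxybut-3-en-2-one, via lithium dienolate 11 (not isolated), via trifluoroacetyl diketone 12 (not isolated)
Conditions: LiN(SiMe3)2, THF, −78 °C; CF3CO2CH2CF3, −78 °C; pH 7 buffer work-up; then MsN3, Et3N, H2O, MeCN, rt
Reagents that add atoms: methanesulfonyl azide, CS(=O)(=O)N=[N+]=[N-]
Why: Detrifluoroacetylative (Regitz-type) diazo transfer, in which the kinetic methyl-side enolate 11 is trifluoroacetylated and the activated diketone 12 takes the diazo group from MsN3 with loss of the trifluoroacetyl group as its sulfonamide, is the established way to diazomethyl enones, and the non-acidic hand-over between the stages should keep the β-methoxy enone from cyclising.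

**Step 6**
Reactants: 9 (R)-4-(tert-butyldimethylsilyloxy)-1-(triisopropylsilyloxy)heptadec-1-yne; 13 (E)-1-diazo-4-methoxybut-3-en-2-one
Product: 18 2-[(2R)-2-(tert-butyldimethylsilyloxy)pentadecyl]-6-methoxy-3-(triisopropylsilyloxy)phenol, via vinylketene 14 (not isolated), via vinylcyclobutenone 15 (not isolated), via dienylketene 16 (not isolated), via cyclohexadienone 17 (not isolated)
Conditions: hν (254 nm, quartz), degassed ClCH2CH2Cl, rt, 13 in modest excess added in portions; then 80 °C
Reagents that add atoms: none
Why: Irradiation expels N2 from 13 and the methoxyvinyl group shifts to the former diazo carbon (photochemical Wolff rearrangement, forming C1–C6) to give vinylketene 14, which adds [2+2] across the electron-rich triple bond of 9 (forming C3–C4 and C1–C2) to give cyclobutenone 15. On heating, 15 opens by four-electron electrocyclic ring opening to dienylketene 16, which closes at C4–C5 to dienone 17 and tautomerises to phenol 18. The closest known reaction type is the Danheiser benzannulation of photochemically generated vinylketenes with siloxyalkynes. The one ring formed, the benzene ring, is closed by thermal disrotatory six-electron electrocyclisation of the dienylketene, the four-membered ring being only a transient. No stereocentre is created that persists, because the sp3 carbons of 15 and 17 are erased on aromatisation and the C2' silyl ether centre is remote from all bond changes. The single selectivity needed is the orientation of the [2+2] addition, which the polarisation of the siloxyalkyne should secure by sending its nucleophilic chain-bearing carbon to the ketene carbonyl carbon, so that the chain ends up ortho to the new hydroxyl and the silyloxy group meta to it, while the E enol ether keeps the methoxy group on the outside during ring closure.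

**Step 7**
Reactants: 18 2-[(2R)-2-(tert-butyldimethylsilyloxy)pentadecyl]-6-methoxy-3-(triisopropylsilyloxy)phenol
Product: 19 3-[(2R)-2-(tert-butyldimethylsilyloxy)pentadecyl]-5-methoxy-2-(triisopropylsilyloxy)cyclohexa-2,5-diene-1,4-dione
Conditions: (KSO3)2NO, aq KH2PO4, methyltrioctylammonium chloride (cat.), CH2Cl2/H2O, rt
Reagents that add atoms: potassium nitrosodisulfonate (Fremy's salt), [K+].[K+].[O]N(S(=O)(=O)[O-])S(=O)(=O)[O-]
Why: In the Teuber oxidation the nitroxyl radical abstracts the phenolic hydrogen and a second equivalent couples at the only free para carbon (C1), the adduct collapsing to the para-quinone, so the regiochemistry is fixed by the substitution pattern of 18, and any loss of the quinonyl silyl group in the aqueous medium would be harmless since step 8 removes it.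

**Step 8**
Reactants: 19 3-[(2R)-2-(tert-butyldimethylsilyloxy)pentadecyl]-5-methoxy-2-(triisopropylsilyloxy)cyclohexa-2,5-diene-1,4-dione
Product: 20 2-hydroxy-3-[(2R)-2-hydroxypentadecyl]-5-methoxycyclohexa-2,5-diene-1,4-dione
Conditions: HF (48 % aq), MeCN, 0 °C → rt
Reagents that add atoms: none
Why: Acidic fluoride desilylation should cleave the secondary alkyl silyl ether and the vinylogous silyl ester together while the methoxyquinone and the stereocentre stay untouched.

**Step 9**
Reactants: 20 2-hydroxy-3-[(2R)-2-hydroxypentadecyl]-5-methoxycyclohexa-2,5-diene-1,4-dione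
Product: 22 (2R)-1-(2-hydroxy-5-methoxy-3,6-dioxocyclohexa-1,4-dien-1-yl)pentadecan-2-yl acetate, via diacetate 21 (not isolated)
Conditions: Ac2O, pyridine, DMAP (cat.), CH2Cl2, 0 °C → rt; then MeOH, rt; dilute HCl work-up
Reagents that add atoms: acetic anhydride, CC(=O)OC(C)=O
Why: DMAP-catalysed acylation esterifies the secondary alcohol irreversibly, whereas the acetate formed on the acidic quinone hydroxyl is a vinylogous mixed anhydride that methanol and DMAP should cleave selectively in the same flask, leaving the alkyl acetate with retention at C2'.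

**Compound list**

1 | tetradecanoyl chloride | CCCCCCCCCCCCCC(=O)Cl | starting material
2 | Meldrum's acid (2,2-dimethyl-1,3-dioxane-4,6-dione) | CC1(C)OC(=O)CC(=O)O1 | starting material
3 | 5-(1-hydroxytetradecylidene)-2,2-dimethyl-1,3-dioxane-4,6-dione (acyl Meldrum's acid, enol form) | CCCCCCCCCCCCCC(O)=C1C(=O)OC(C)(C)OC1=O | intermediate
4 | methyl 3-oxohexadecanoate | CCCCCCCCCCCCCC(=O)CC(=O)OC | intermediate
5 | methyl (3R)-3-hydroxyhexadecanoate | CCCCCCCCCCCCC[C@H](CC(=O)OC)O | intermediate
6 | methyl (3R)-3-(tert-butyldimethylsilyloxy)hexadecanoate | CCCCCCCCCCCCC[C@H](CC(=O)OC)O[Si](C)(C)C(C)(C)C | intermediate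
7 | lithium (4R)-1,1-dibromo-4-(tert-butyldimethylsilyloxy)heptadec-1-en-2-olate | CCCCCCCCCCCCC[C@H](CC([O-])=C(Br)Br)O[Si](C)(C)C(C)(C)C.[Li+] | intermediate
8 | lithium (4R)-4-(tert-butyldimethylsilyloxy)heptadec-1-yn-1-olate | CCCCCCCCCCCCC[C@H](CC#C[O-])O[Si](C)(C)C(C)(C)C.[Li+] | intermediate
9 | (R)-4-(tert-butyldimethylsilyloxy)-1-(triisopropylsilyloxy)heptadec-1-yne | CCCCCCCCCCCCC[C@H](CC#CO[Si](C(C)C)(C(C)C)C(C)C)O[Si](C)(C)C(C)(C)C | intermediate
10 | (E)-4-methoxybut-3-en-2-one | CO/C=C/C(C)=O | starting material
11 | lithium (E)-4-methoxybuta-1,3-dien-2-olate | CO/C=C/C([O-])=C.[Li+] | intermediate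
12 | (E)-1,1,1-trifluoro-6-methoxyhex-5-ene-2,4-dione | CO/C=C/C(=O)CC(=O)C(F)(F)F | intermediate
13 | (E)-1-diazo-4-methoxybut-3-en-2-one | CO/C=C/C(=O)C=[N+]=[N-] | intermediate
14 | (E)-4-methoxybuta-1,3-dien-1-one ((2-methoxyvinyl)ketene) | CO/C=C/C=C=O | intermediate
15 | 2-[(2R)-2-(tert-butyldimethylsilyloxy)pentadecyl]-4-[(E)-2-methoxyethenyl]-3-(triisopropylsilyloxy)cyclobut-2-en-1-one (both C4 epimers) | CCCCCCCCCCCCC[C@H](CC1=C(O[Si](C(C)C)(C(C)C)C(C)C)C(/C=C/OC)C1=O)O[Si](C)(C)C(C)(C)C | intermediate
16 | (3E,5E)-2-[(2R)-2-(tert-butyldimethylsilyloxy)pentadecyl]-6-methoxy-3-(triisopropylsilyloxy)hexa-1,3,5-trien-1-one | CCCCCCCCCCCCC[C@H](CC(=C=O)/C(O[Si](C(C)C)(C(C)C)C(C)C)=C\C=C\OC)O[Si](C)(C)C(C)(C)C | intermediate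
17 | 2-[(2R)-2-(tert-butyldimethylsilyloxy)pentadecyl]-6-methoxy-3-(triisopropylsilyloxy)cyclohexa-2,4-dien-1-one (both C6 epimers) | CCCCCCCCCCCCC[C@H](CC1=C(O[Si](C(C)C)(C(C)C)C(C)C)C=CC(OC)C1=O)O[Si](C)(C)C(C)(C)C | intermediate
18 | 2-[(2R)-2-(tert-butyldimethylsilyloxy)pentadecyl]-6-methoxy-3-(triisopropylsilyloxy)phenol | CCCCCCCCCCCCC[C@H](Cc1c(O)c(OC)ccc1O[Si](C(C)C)(C(C)C)C(C)C)O[Si](C)(C)C(C)(C)C | intermediate
19 | 3-[(2R)-2-(tert-butyldimethylsilyloxy)pentadecyl]-5-methoxy-2-(triisopropylsilyloxy)cyclohexa-2,5-diene-1,4-dione | CCCCCCCCCCCCC[C@H](CC1=C(O[Si](C(C)C)(C(C)C)C(C)C)C(=O)C=C(OC)C1=O)O[Si](C)(C)C(C)(C)C | intermediate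
20 | 2-hydroxy-3-[(2R)-2-hydroxypentadecyl]-5-methoxycyclohexa-2,5-diene-1,4-dione | CCCCCCCCCCCCC[C@H](CC1=C(O)C(=O)C=C(OC)C1=O)O | intermediate
21 | (2R)-1-(2-acetoxy-5-methoxy-3,6-dioxocyclohexa-1,4-dien-1-yl)pentadecan-2-yl acetate | CCCCCCCCCCCCC[C@H](CC1=C(OC(C)=O)C(=O)C=C(OC)C1=O)OC(C)=O | intermediate
22 | (2R)-1-(2-hydroxy-5-methoxy-3,6-dioxocyclohexa-1,4-dien-1-yl)pentadecan-2-yl acetate (CNP0332196.1) | CCCCCCCCCCCCC[C@H](CC1=C(O)C(=O)C=C(OC)C1=O)OC(C)=O | target

**Step count**

Total steps: 9. Longest linear sequence: 8 steps (steps 1–4 and 6–9); step 5 is the one-step side branch.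

**Steps most likely to fail**

Step 6. The photochemical stage may lose material through E/Z scrambling of the enol ether, secondary photolysis of the phenol at 254 nm, acylation of the product phenol by excess ketene, or acid-triggered breakdown of the siloxyalkyne before the [2+2] addition. The fallback sets out from 9 and generates the same ketene without light. Commercial (E)-4-methoxybut-2-enoic acid is treated with (COCl)2 and catalytic DMF in CH2Cl2 to give (E)-4-methoxybut-2-enoyl chloride F1. F1 is added slowly to 9 and Et3N in CH2Cl2 at 0 °C to rt, so that 1,4-dehydrochlorination releases ketene 14, which 9 traps as cyclobutenone 15. Heating 15 in toluene at 80–110 °C then carries it through 16 and 17, and the fallback comes back to the route at 18. Vinylketene generation from unsaturated acid chlorides and [2+2] trapping by electron-rich alkynes is a known reaction type.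

Step 4. The ester may be enolised by the hindered amide base with β-elimination of the silyloxy group, the carbenoid rearrangement may be incomplete, or the ynolate may be silylated on carbon instead of oxygen. The fallback sets out from 6 and reaches the ynolate by oxidation of an acetylide. Reduction of 6 with i-Bu2AlH in CH2Cl2 at −78 °C gives (3R)-3-(tert-butyldimethylsilyloxy)hexadecanal F2. Ohira–Bestmann homologation (dimethyl (1-diazo-2-oxopropyl)phosphonate, K2CO3, MeOH, 0 °C → rt) gives (4R)-4-(tert-butyldimethylsilyloxy)heptadec-1-yne F3. Deprotonation of F3 with n-BuLi in THF at −78 °C and oxidation of the acetylide with lithium tert-butyl peroxide (from t-BuOOH and LiN(SiMe3)2, −78 → 0 °C) gives ynolate 8, and i-Pr3SiOTf at −78 °C brings the fallback back to the route at 9.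

Step 5. The trifluoroacetylated intermediate may cyclise with loss of methanol to a pyranone, or nucleophiles may add to the β-methoxy enone during diazo transfer. The fallback sets out from 10 and avoids the 1,3-diketone altogether. Silylation of 10 with Me3SiCl, Et3N and catalytic ZnCl2 gives (E)-1-methoxy-3-(trimethylsilyloxy)buta-1,3-diene F4. N-Bromosuccinimide in THF at 0 °C converts F4 into (E)-1-bromo-4-methoxybut-3-en-2-one F5. N,N'-Ditosylhydrazine and DBU in THF at 0 °C then convert the bromomethyl ketone, by N-alkylation and double sulfinate elimination, into the diazoketone, and the fallback comes back to the route at 13.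

**Further compounds**

F1 | step 6 | (E)-4-methoxybut-2-enoyl chloride | COC/C=C/C(Cl)=O
F2 | step 4 | (3R)-3-(tert-butyldimethylsilyloxy)hexadecanal | CCCCCCCCCCCCC[C@H](CC=O)O[Si](C)(C)C(C)(C)C
F3 | step 4 | (4R)-4-(tert-butyldimethylsilyloxy)heptadec-1-yne | CCCCCCCCCCCCC[C@H](CC#C)O[Si](C)(C)C(C)(C)C
F4 | step 5 | (E)-1-methoxy-3-(trimethylsilyloxy)buta-1,3-diene | CO/C=C/C(=C)O[Si](C)(C)C
F5 | step 5 | (E)-1-bromo-4-methoxybut-3-en-2-one | CO/C=C/C(=O)CBr
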